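A single reversible step between E and Q cannot lift X to a peak and then lower it, yet X in the noon run goes from 30.8% at 4.00 min to 23.5% at 12.0 min. E and X together stay near the charge, at 99.9% in that last reading, so X is a form of E, and Q, which is not among the readings, must be leaving by another way.

| flask | E | Q | Z | remark | time |
|---|---|---|---|---|---|
| noon | 0.034 M | 0.055 M | 0.050 M | run made earlier |  |
| winter | 0.075 M | 0.055 M | 0.050 M | run made earlier |  |
| dusk | 0.050 M | 0.055 M | 0.025 M | run made earlier |  |
| Tuesday's | 0.050 M | 0.0550 M | 0.0500 M |  | 20 min |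
| Friday's | 0.050 M | 0.0550 M | 0.0500 M |  | 40 min |

| run | time / min | X / % | E / % |
|---|---|---|---|
| noon | 1.00 | 18.4 | 82.0 |
| noon | 1.50 | 23.1 | 77.2 |
| noon | 2.50 | 27.7 | 71.2 |
| noon | 4.00 | 30.8 | 68.8 |
| noon | 8.00 | 27.7 | 71.6 |
| noon | 12.0 | 23.5 | 76.4 |
| winter | 0.833 | 15.2 | 85.2 |
| winter | 2.50 | 24.6 | 74.4 |
| winter | 4.00 | 25.8 | 73.8 |
| winter | 6.00 | 25.0 | 74.5 |
| winter | 10.0 | 21.7 | 76.1 |
| winter | 12.0 | 19.8 | 78.7 |
| dusk | 1.00 | 17.2 | 81.9 |
| dusk | 3.00 | 29.6 | 71.5 |
| dusk | 6.00 | 29.3 | 70.2 |
| dusk | 8.00 | 27.5 | 72.6 |
| dusk | 12.0 | 23.1 | 76.9 |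

(scatter of a reading: 0.5 percentage points)



1. which of these there is most of at the end, counted by the E in it, Tuesday's (E / X)
2. which of these there is most of at the end, counted by the E in it, Friday's (E / X)
3. final amount of the leader among these, as a percentage of the E charged, in Tuesday's
4. final amount of the leader among these, as a percentage of the E charged, in Friday's

What can stand in for free Q? Taking E + Q ⇌ X as a pre-equilibrium, the bound ratio, X over E as fractions of the E charged, follows free Q.

How fast does that ratio fall? Late in the noon run its logarithm drops at 0.0573 /min. The dusk run, with less Z, reads 0.0580 /min, and the winter run, with more E, reads 0.0480 /min, less than the noon run. Tuesday's flask has Z and Q as in noon and winter, with E between theirs, so the mean of those two readings serves: 0.0527 /min, the fall rate of the bound ratio.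

Where does Tuesday's flask end? The same mean gives a ratio of 0.280 at 12.0 min. Carried to 20 min at the fall rate, it becomes 0.183, so this reckoning puts E at 84.5%, in the lead.

Friday's flask is the same recipe, later, so that answer goes back in as the start. The ratio becomes 0.0640, and this reckoning puts E at 94.0%.

The forecast names E at 86% for Tuesday's and E at 97% for Friday's, higher than this reckoning, and holds that “The later fall in X means Q is being drained”.

The flask gives E at 83.6%, with X at 15.8%, in Tuesday's, and E at 92.4%, with X at 6.37%, in Friday's.

    E + Q ⇌ X (K = 27.2 /M, k = 4.98 /M/min)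
    Z + Q ⇌ J (K = 12.3 /M, k = 3.09 /M/min)
    E → D (k = 3.64 × 10⁻⁴ /min)
    Q → G (k = 0.155 /min)
    Z ⇌ L (K = 0.430, k = 0.0196 /min)

In Friday's the relaxation of E + Q and X has a half-life of 1.64 min at the end, shorter than the 4.5 min half-life of Q on the path to G, and that in turn is shorter than the half-life of 13.2 min that the fall rate gives the bound ratio, while Q also stands in X and J. Carried over 20.0 min from Tuesday's final ratio of 0.189, the fall rate gives 0.0659, and Friday's flask stands at 0.0690.

(Readings and results are simulated with constants of no real substance; noise was put on by code.)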